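# Suaveolindole (10) from (R)-pulegone: oxygen on C1 exchanged for the C3 chain by a tandem [2,3]-Wittig / anionic oxy-Cope relay

Numbering follows the name 3-[(1S,2R,3R)-2-(1H-indol-3-ylmethyl)-2,3-dimethyl-6-(propan-2-ylidene)cyclohexyl]propanoic acid. C1–C6 are the ring atoms and C7 is the exocyclic alkene carbon. C3′–C2′–C1′ is the side chain, counted from the ring to the carboxyl carbon.

## The problem

1. Suaveolindole (10) is a 3,4-seco sesquiterpene with one cyclohexane ring and nothing fused to it, so no second ring can relay stereochemistry.
2. C3 (H, CH3), C2 (quaternary: CH3, CH2-indol-3-yl) and C1 (H, CH2CH2CO2H) are contiguous stereocentres. The C3 methyl is cis to the indolylmethyl group and the C2 methyl is cis to the chain. In the chair with the C3 methyl equatorial, the indolylmethyl group and the chain are therefore trans-diaxial, and A(1,3) strain with the isopropylidene group favours this axial chain.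
3. The hardest bond is C1–C3′. C1 is secondary, neopentyl on the C2 side and flanked by a tetrasubstituted alkene on the C6 side, so SN2 chemistry is excluded and intermolecular additions should be slow.
4. C3 can control C2 through alkylation of a C1=C2 enolate anti to the C3 methyl. C2 and C3 together can control C1, but only if carbon rather than hydrogen arrives last at a trigonal C1, because reagents come from the face opposite the axial indolylmethyl group.
5. The C6=C7 bond cannot be placed reliably by elimination or by olefination of a hindered, epimerisable ketone. Once present it is easily protonated to a tertiary cation within reach of indole C2 and of the carboxyl group. The 3-alkylindole itself does not survive strong acid, electrophilic halogen or peracid.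
6. The feature that makes the key step possible is the chain O=C1′–C2′–C3′–C1–C6=C7, a δ,ε-unsaturated carbonyl array and hence the retron of an oxy-Cope rearrangement. Within it, C1–C6=C7 is an allyl triad whose far end C7 carries two identical methyl groups, so C7 can be made quaternary and released again without stereochemical or regiochemical trace.
7. C1–C6, C7 with its two methyls, and the C3 methyl form the intact skeleton of (R)-pulegone (1). It has the correct C3 configuration, the alkene in place and oxygen on C1.

## Retrosynthesis

**10 ⇒ 9.** No skeletal bond is cut; the carboxyl group is taken back to aldehyde 9. This is preferred to an ester-level precursor because the one pericyclic process that makes C1–C3′ and C6=C7 together ends in an aldehyde enolate. The price is one mild oxidation that must spare the indole and the alkene.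

**9 ⇒ 8.** C1–C3′ is cut and C1′ is rejoined to C7. This moves the double bond from C6=C7 to C1=C6 and gives the 1,5-dien-3-ol(ate) 8.
- The neighbouring cuts treat C1 as an SN2/SN2′ electrophile, as the α-carbon of a C6 ketone, or as a radical. Against them, this cut makes the crowded bond intramolecularly at a trigonal C1, with carbon arriving last.
- The alkene can return only to C6=C7.
- 8 has one relevant stereocentre fewer than 9, because its carbinol centre is lost again.
- The forward anionic oxy-Cope rearrangement must choose the ring face anti to the pseudoaxial indolylmethyl group.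

**8 ⇒ 7.** C7–C1′ is cut and the oxygen is rejoined to C1, so 8 is the [2,3]-Wittig product of the bis-allylic ether 7.
- Building 8 from an allyl-metal reagent and acrolein would need an allylic halide of a system that eliminates readily. This cut avoids that.
- It also leaves the alkoxide ready for the next shift, so both shifts can run in one flask.
- 7 is far easier to reach than 9. The hindered C–C bond has become a C–O bond at the same carbon, and all three chain carbons come from one allyl group.
- The forward reaction needs metalation at the OCH2 group and [2,3]- over [1,2]-shift.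

**7 ⇒ 6 ⇒ 5 ⇒ 4.** The N–H is re-masked as N-Boc (6), the O–C1′ bond is cut (allylic alcohol 5), and the C1–H bond is removed (enone 4). These are functional-group operations on an unchanged skeleton. The C1 configuration in 5–7 is irrelevant because it is erased later. The carbamate is needed only while oxygen is allylated, since a free indole would be allylated instead.

**4 ⇒ 3 ⇒ 1 + 2.** C2–CH3 is cut first, then C2–CH2(indolyl).
- The C1 carbonyl activates C2 for both bonds.
- The order is dictated by stereochemistry. The last electrophile enters anti to the C3 methyl, and that group must be CH3.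
- The precursors are (R)-pulegone (1), which supplies ten of the fifteen terpenoid carbons, C3 and the alkene, and the stable bromide 2.
- The forward reactions need α′- rather than γ-enolisation of the enone.

## Roads not taken

**Alternative 1:** This is the most obvious route.
- Cuts: C6=C7 (olefination), C1–C3′ and C2–CH3 (vicinal difunctionalisation of an enone).
- Forward key step: Me2CuLi adds to (R)-3-(indol-3-ylmethyl)-4-methylcyclohex-2-enone A1 anti to the ring methyl. The enolate is trapped with methyl acrylate to give keto ester A2, and the C6 ketone is then converted into the isopropylidene group.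
- Why the chosen plan is better:
  - A1 needs its own asymmetric synthesis.
  - In A2 the chain must be axial and anti to the axial indolylmethyl group. That is the less stable epimer α to a ketone, so it is at risk under any basic olefination.
  - Isopropylidenation of a ketone next to that crowded centre, in the presence of an ester, needs a multi-step sequence.
  - In the chosen plan the alkene is never made; it is inherited.

**Alternative 2:**
- Cuts: C1–C6 and C2–C3, a retro-Diels–Alder after adding a C4=C5 double bond and hydrating C6=C7.
- Forward key step: an endo-selective Diels–Alder reaction, catalysed by a chiral Lewis acid, of dienyl silyl ether A3 with the trisubstituted enal A4 gives cyclohexene A5. This is followed by reductive alkylation of indole with the neopentyl aldehyde group of A5, dehydration and diimide reduction.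
- It would set all three centres at once.
- Why the chosen plan is better:
  - An α-methyl-β-alkyl enal is a poor dienophile, and the diene is 1,4-disubstituted.
  - The tertiary dienylic C–O bond of A3 should ionise under the Lewis acid that is needed.
  - The two alkyl-capped diene ends give little electronic bias for regiochemistry.
  - A fourth stereocentre and a ring alkene must be erased afterwards, ending in a dehydration of uncertain direction.

**Alternative 3:**
- Cut: C1′ is reconnected to C7, restoring the biogenetic ring A as decalone A6.
- Forward key step: Baeyer–Villiger oxidation of A6 to ε-lactone A7, then acid-induced opening of the tertiary ester to the acid and the alkene.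
- Why the chosen plan is better:
  - A6 is more complex than the target, with an extra ring and four contiguous stereocentres.
  - The peracid is incompatible with a 3-alkylindole.
  - The C7 cation released from A7 can lose a proton in three directions and lies next to indole C2.
  - In the chosen plan the same C7 becomes quaternary and is released again under basic, concerted conditions, so the alkene position is fixed.

Key step: step 6

Assumption: the given SMILES is read as (1S,2R,3R)-10. C3 of 10 corresponds in space to C5 of (R)-(+)-pulegone. Bromide 2 is treated as a catalogue compound.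

## Steps

**Step 1**
Reactants: 1 (R)-(+)-pulegone; 2 tert-butyl 3-(bromomethyl)indole-1-carboxylate
Product: 3 tert-butyl 3-{[(1S,2R)-2-methyl-6-oxo-5-(propan-2-ylidene)cyclohexyl]methyl}indole-1-carboxylate (trans isomer drawn)
Conditions: LDA (commercial solution, 1.05 equiv), THF, −78 °C; then 2, −78 → −30 °C
Reagents that add atoms: none
Why: Kinetic deprotonation of the s-cis enone takes the α′-CH2 (future C2) and gives the cross-conjugated lithium enolate, which should be alkylated by the benzylic-type bromide (enolate SN2 alkylation) mainly anti to the neighbouring methyl group. The new centre is planarised again in step 2, so its configuration is irrelevant; the Boc group keeps 2 from ionising and masks N–H.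

**Step 2**
Reactants: 3 tert-butyl 3-{[(1S,2R)-2-methyl-6-oxo-5-(propan-2-ylidene)cyclohexyl]methyl}indole-1-carboxylate
Product: 4 tert-butyl 3-{[(1R,2R)-1,2-dimethyl-6-oxo-5-(propan-2-ylidene)cyclohexyl]methyl}indole-1-carboxylate
Conditions: LDA (1.1 equiv), THF, −78 → −40 °C; MeI, DMPU, −78 → 0 °C
Reagents that add atoms: iodomethane, CI
Why: A second kinetic enolisation gives the tetrasubstituted C1=C2 enolate, in which A(1,2) strain with the indolylmethyl arm turns the C3 methyl pseudoaxial, so MeI should enter axially from the opposite face (alkylation of a 2,3-disubstituted cyclohexanone enolate). This sets C2 as (R), with CH3 trans and CH2-indolyl cis to the C3 methyl, which is why methylation comes second.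

**Step 3**
Reactants: 4 tert-butyl 3-{[(1R,2R)-1,2-dimethyl-6-oxo-5-(propan-2-ylidene)cyclohexyl]methyl}indole-1-carboxylate
Product: 5 tert-butyl 3-{[(1R,2R,6R)-6-hydroxy-1,2-dimethyl-5-(propan-2-ylidene)cyclohexyl]methyl}indole-1-carboxylate
Conditions: NaBH4, CeCl3·7H2O, MeOH, −20 → 0 °C; neutral work-up
Reagents that add atoms: none
Why: Luche 1,2-reduction; the fully substituted β-carbon disfavours 1,4-attack and the buffered medium should spare the carbamate. Hydride is expected on the axial trajectory opposite the axial indolylmethyl group (equatorial alcohol, drawn), but this centre is erased in step 6, so either epimer serves.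

**Step 4**
Reactants: 5 tert-butyl 3-{[(1R,2R,6R)-6-hydroxy-1,2-dimethyl-5-(propan-2-ylidene)cyclohexyl]methyl}indole-1-carboxylate
Product: 6 tert-butyl 3-{[(1R,2R,6R)-1,2-dimethyl-6-(prop-2-en-1-yloxy)-5-(propan-2-ylidene)cyclohexyl]methyl}indole-1-carboxylate
Conditions: Et2Zn (0.5 equiv), THF, 0 °C; then allyl acetate, Pd(OAc)2 (5 mol %), 2-(di-tert-butylphosphino)biphenyl (7.5 mol %), rt
Reagents that add atoms: allyl acetate, C=CCOC(C)=O
Why: Pd-catalysed allylic etherification through the zinc alkoxide (Tsuji–Trost O-allylation) works without a free sodium or potassium alkoxide, which could attack the indole carbamate. The carbamate is needed here because a free 3-alkylindole would be allylated at N or C3 by the π-allyl complex.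

**Step 5**
Reactants: 6 tert-butyl 3-{[(1R,2R,6R)-1,2-dimethyl-6-(prop-2-en-1-yloxy)-5-(propan-2-ylidene)cyclohexyl]methyl}indole-1-carboxylate
Product: 7 3-{[(1R,2R,6R)-1,2-dimethyl-6-(prop-2-en-1-yloxy)-5-(propan-2-ylidene)cyclohexyl]methyl}-1H-indole
Conditions: K2CO3 (cat.), MeOH, 45 °C
Reagents that add atoms: none
Why: Indole carbamates are acyl-azole-like and undergo base-catalysed methanolysis, while the bis-allylic ether is inert. The free N–H is wanted because the first equivalent of base in step 6 turns it into an inert indolide, whereas a Boc group would be attacked by n-BuLi.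

**Step 6**
Reactants: 7 3-{[(1R,2R,6R)-1,2-dimethyl-6-(prop-2-en-1-yloxy)-5-(propan-2-ylidene)cyclohexyl]methyl}-1H-indole
Product: 9 3-[(1S,2R,3R)-2-(1H-indol-3-ylmethyl)-2,3-dimethyl-6-(propan-2-ylidene)cyclohexyl]propanal, via dienolate 8 (not isolated)
Conditions: n-BuLi (2.2 equiv), THF, −78 → −20 °C; then KOt-Bu, 18-crown-6 (2.5 equiv each), −20 → 40 °C; inverse quench into cold aq NH4Cl
Reagents that add atoms: none
Why: The first equivalent of n-BuLi makes the inert indolide and the second removes a proton from the unhindered OCH2 (C1′), not from the shielded, more substituted C1–H, as is the rule for unsymmetrical bis-allylic ethers. The α-oxyallyl anion then undergoes a suprafacial [2,3]-Wittig shift through a five-membered envelope in which C1′ bonds to C7, the C1–O bond breaks and the double bond moves to C1=C6, giving dienolate 8; the C–O bond can stand perpendicular to the alkene because A(1,3) strain with the Z-methyl already pushes the oxygen out of the alkene plane. Exchange of lithium for crown-complexed potassium releases the anionic oxy-Cope rearrangement (six-membered chair, C3′ bonds to C1, C1′–C7 breaks), helped by the gem-dimethyl group on the breaking bond and made irreversible by formation of the aldehyde enolate. The closest known reaction type is the tandem [2,3]-Wittig/anionic oxy-Cope reaction of bis-allylic ethers, and the first stage parallels [2,3]-Wittig shifts of 2-alkylidenecycloalkyl ethers. No ring is closed, since both cyclic arrays exist only in the transition states. The one surviving new stereocentre is C1: in the half-chair of 8 the equatorial C3 methyl places C2–CH3 pseudoequatorial and the C2–CH2-indolide pseudoaxial, so the vinyl terminus should add axially to the opposite face, trans to the indolylmethyl group and cis to C2–CH3, giving (1S), whereas the flipped half-chair would demand attack syn-axial to the C3 methyl. The ether centre of 7 and the carbinol centre of 8 are both destroyed, so their configurations do not matter. The step needs [2,3] over [1,2] shift (secured by low temperature in the first stage), [3,3] over alkoxide fragmentation (an unstabilised allyl anion is a poor leaving group) and fidelity of the alkene position, which is secured because the double bond can return only to C6=C7.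

**Step 7**
Reactants: 9 3-[(1S,2R,3R)-2-(1H-indol-3-ylmethyl)-2,3-dimethyl-6-(propan-2-ylidene)cyclohexyl]propanal
Product: 10 suaveolindole, 3-[(1S,2R,3R)-2-(1H-indol-3-ylmethyl)-2,3-dimethyl-6-(propan-2-ylidene)cyclohexyl]propanoic acid
Conditions: AgNO3, NaOH, EtOH–H2O, 0 °C → rt; then 1 M HCl to pH 4, 0 °C
Reagents that add atoms: sodium hydroxide, [Na+].[OH-] (oxygen source through the aldehyde hydrate; Ag2O formed in the flask is the oxidant)
Why: Silver(I) oxide oxidation of an aldehyde (Tollens type) produces no electrophilic halogen or peroxy species, so the indole and the tetrasubstituted alkene should survive. Aldehyde 9 is used at once and kept away from acid, because it could close onto C7 in a carbonyl-ene reaction; no stereocentre is α to the carbonyl, so none can epimerise.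

## Compound list

1 | (R)-(+)-pulegone, (5R)-5-methyl-2-(propan-2-ylidene)cyclohexan-1-one | CC(C)=C1CC[C@@H](C)CC1=O | starting material
2 | tert-butyl 3-(bromomethyl)indole-1-carboxylate | CC(C)(C)OC(=O)n1cc(CBr)c2ccccc12 | starting material
3 | tert-butyl 3-{[(1S,2R)-2-methyl-6-oxo-5-(propan-2-ylidene)cyclohexyl]methyl}indole-1-carboxylate | CC(C)=C1CC[C@@H](C)[C@H](Cc2cn(C(=O)OC(C)(C)C)c3ccccc23)C1=O | intermediate
4 | tert-butyl 3-{[(1R,2R)-1,2-dimethyl-6-oxo-5-(propan-2-ylidene)cyclohexyl]methyl}indole-1-carboxylate | CC(C)=C1CC[C@@H](C)[C@@](C)(Cc2cn(C(=O)OC(C)(C)C)c3ccccc23)C1=O | intermediate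
5 | tert-butyl 3-{[(1R,2R,6R)-6-hydroxy-1,2-dimethyl-5-(propan-2-ylidene)cyclohexyl]methyl}indole-1-carboxylate | CC(C)=C1CC[C@@H](C)[C@@](C)(Cc2cn(C(=O)OC(C)(C)C)c3ccccc23)[C@H]1O | intermediate
6 | tert-butyl 3-{[(1R,2R,6R)-1,2-dimethyl-6-(prop-2-en-1-yloxy)-5-(propan-2-ylidene)cyclohexyl]methyl}indole-1-carboxylate | CC(C)=C1CC[C@@H](C)[C@@](C)(Cc2cn(C(=O)OC(C)(C)C)c3ccccc23)[C@H]1OCC=C | intermediate
7 | 3-{[(1R,2R,6R)-1,2-dimethyl-6-(prop-2-en-1-yloxy)-5-(propan-2-ylidene)cyclohexyl]methyl}-1H-indole | CC(C)=C1CC[C@@H](C)[C@@](C)(Cc2c[nH]c3ccccc23)[C@H]1OCC=C | intermediate
8 | 4-[(3R,4R)-3-(1H-indol-3-ylmethyl)-3,4-dimethylcyclohex-1-en-1-yl]-4-methylpent-1-en-3-ol (present in the flask as its N,O-dimetal salt; neutral form drawn; carbinol centre left open, both epimers converge) | C=CC(O)C(C)(C)C1=C[C@](C)(Cc2c[nH]c3ccccc23)[C@H](C)CC1 | intermediate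
9 | 3-[(1S,2R,3R)-2-(1H-indol-3-ylmethyl)-2,3-dimethyl-6-(propan-2-ylidene)cyclohexyl]propanal | CC(C)=C1CC[C@@H](C)[C@@](C)(Cc2c[nH]c3ccccc23)[C@@H]1CCC=O | intermediate
10 | suaveolindole | CC(C)=C1CC[C@@H](C)[C@@](C)(Cc2c[nH]c3ccccc23)[C@@H]1CCC(=O)O | target

## Step count and least certain steps

Total step count: 7. Longest linear sequence: 7 (from 1).

**Step 6 (key step).**
- Most likely failure: in the first stage, homolytic [1,2]- and [1,4]-shifts through a radical pair may compete with the [2,3]-shift. The migrating carbon C1 is a well-stabilised allylic centre and the receiving carbon C7 is fully substituted.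
- Incomplete exchange of lithium for potassium would also stall the second stage.
- Fallback: it sets out from 5 and replaces the sigmatropic first stage by a polar C–C bond formation.
  - Alcohol 5 is phosphorylated to the allylic diethyl phosphate F1.
  - F1 is reduced with CrCl2/LiI to the allylchromium species. In a Nozaki–Hiyama-type addition to acrolein this should react at its more substituted end C7 and give the N-Boc dienol F2.
  - Methanolysis of the carbamate gives 8, where the route is rejoined. Isolated 8 is then rearranged with KH/18-crown-6 to 9.

**Step 2.**
- Most likely failure: γ-deprotonation at a methyl group of the isopropylidene unit, because the remaining α′-hydrogen is tertiary and crowded. This would be followed by methylation at C6 with deconjugation. Facial selectivity may also be only moderate.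
- Fallback: it sets out from 1 and generates the enolate by reduction instead of deprotonation.
  - The lithium enolate of 1 is added to tert-butyl 3-formylindole-1-carboxylate to give the aldol F3.
  - F3 is dehydrated under mild acid catalysis to the (E)-arylidene ketone F4.
  - Conjugate reduction of the less substituted enone arm with L-Selectride gives the same C1=C2 enolate regiospecifically. Trapping with MeI returns the route at 4.

**Step 4.**
- Most likely failure: slow capture of the π-allyl complex by the hindered zinc alkoxide, leaving time for transfer of the carbamate from nitrogen to oxygen.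
- Fallback: it sets out from 5 and makes the C–O bond within an ion pair. Acylation with allyl chloroformate/pyridine gives the mixed allyl carbonate F5. With Pd(PPh3)4 this should ionise at the unhindered allyl group, lose CO2 and collapse to 6.

**Step 7.**
- Most likely failure: aldol self-condensation of the unbranched aldehyde in the alkaline medium, and slow oxidative attack on the electron-rich indole C2=C3 bond.
- Fallback: it sets out from 9 and returns at 10 by biocatalysis. An aldehyde dehydrogenase with NAD+, recycled by an NADH oxidase under air in phosphate buffer (pH 8) with a cosolvent, oxidises only the formyl group. It makes no new compound (F0).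

## Further compounds

F1 | step 6 | tert-butyl 3-{[(1R,2R,6R)-6-(diethoxyphosphoryloxy)-1,2-dimethyl-5-(propan-2-ylidene)cyclohexyl]methyl}indole-1-carboxylate | CC(C)=C1CC[C@@H](C)[C@@](C)(Cc2cn(C(=O)OC(C)(C)C)c3ccccc23)[C@H]1OP(=O)(OCC)OCC
F2 | step 6 | tert-butyl 3-{[(1R,6R)-3-(3-hydroxy-2-methylpent-4-en-2-yl)-1,6-dimethylcyclohex-2-en-1-yl]methyl}indole-1-carboxylate (carbinol centre open) | C=CC(O)C(C)(C)C1=C[C@](C)(Cc2cn(C(=O)OC(C)(C)C)c3ccccc23)[C@H](C)CC1
F3 | step 2 | tert-butyl 3-{hydroxy[(2R)-2-methyl-6-oxo-5-(propan-2-ylidene)cyclohexyl]methyl}indole-1-carboxylate (mixture at the two new centres) | CC(C)=C1CC[C@@H](C)C(C(O)c2cn(C(=O)OC(C)(C)C)c3ccccc23)C1=O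
F4 | step 2 | tert-butyl 3-{(E)-[(2R)-2-methyl-6-oxo-5-(propan-2-ylidene)cyclohexylidene]methyl}indole-1-carboxylate | CC(C)=C1CC[C@@H](C)/C(=C\c2cn(C(=O)OC(C)(C)C)c3ccccc23)C1=O
F5 | step 4 | tert-butyl 3-{[(1R,2R,6R)-1,2-dimethyl-6-(prop-2-en-1-yloxycarbonyloxy)-5-(propan-2-ylidene)cyclohexyl]methyl}indole-1-carboxylate | CC(C)=C1CC[C@@H](C)[C@@](C)(Cc2cn(C(=O)OC(C)(C)C)c3ccccc23)[C@H]1OC(=O)OCC=C
F0 | step 7 | none | none
A1 | alternative 1 | (4R)-3-(1H-indol-3-ylmethyl)-4-methylcyclohex-2-en-1-one | O=C1C=C(Cc2c[nH]c3ccccc23)[C@H](C)CC1
A2 | alternative 1 | methyl 3-[(1S,2R,3R)-2-(1H-indol-3-ylmethyl)-2,3-dimethyl-6-oxocyclohexyl]propanoate | O=C1CC[C@@H](C)[C@@](C)(Cc2c[nH]c3ccccc23)[C@@H]1CCC(=O)OC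
A3 | alternative 2 | triethyl{[(3E,5E)-2-methylhepta-3,5-dien-2-yl]oxy}silane | C/C=C/C=C/C(C)(C)O[Si](CC)(CC)CC
A4 | alternative 2 | methyl (4E)-5-methyl-6-oxohex-4-enoate | O=C/C(C)=C/CCC(=O)OC
A5 | alternative 2 | methyl 3-{6-formyl-5,6-dimethyl-2-[2-(triethylsilyloxy)propan-2-yl]cyclohex-3-en-1-yl}propanoate (endo adduct; formyl, C5 methyl and silyloxypropyl group cis, chain trans to them) | CC(C)(O[Si](CC)(CC)CC)[C@H]1C=C[C@@H](C)[C@@](C)(C=O)[C@@H]1CCC(=O)OC
A6 | alternative 3 | trans-fused 5-(1H-indol-3-ylmethyl)-1,1,5,6-tetramethyloctahydronaphthalen-2(1H)-one | O=C1CC[C@H]2[C@](C)(Cc3c[nH]c4ccccc34)[C@H](C)CC[C@@H]2C1(C)C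
A7 | alternative 3 | ε-lactone from oxygen insertion between the carbonyl and the gem-dimethyl carbon of A6 | O=C1CC[C@H]2[C@](C)(Cc3c[nH]c4ccccc34)[C@H](C)CC[C@@H]2C(C)(C)O1
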